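**Plan**
- Retrosynthesis: the lactone is opened to a 6,12-diol and the C8 ester taken back to a C8 ketone; the O–C10 bond of the oxolane is cut as a retro-oxa-Michael addition of the C3 ketone hydrate to a C8 enone; the C1–C10 bond is then cut as a retro-oxy-Cope shift, which re-forms a C3–C8 bond.
- This gives a cyclohexene C3–C4(Me)=C5–C6–C7–C8, which is the ring of (S)-carvone: its carbonyl carbon is C3, its ring alkene is C4=C5 (hence Z in the large ring), its isopropenyl group is C11–C13 on C7.
- Forward: carvone receives oxygen at C8 (Rubottom), a vinyl group on C3 (C2, C1), oxygen at C6 (allylic oxidation, then reduction), oxygen at C12 (SeO2) and a silyloxypropynyl group on C8 (C9, C10, C14).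
- Ring order: the carvone six-ring is expanded to the ten-membered carbocycle by forming C1–C10; the oxolane closes in the same flask; the lactone is made last.
- Enabling feature: C3 and C8 both carry oxygen and are linked by C2–C1–C10–C9, so they are the two carbinol carbons of a 1-vinyl-2-alkynyl-cyclohexane-1,2-diol; the surviving π bond makes C10 the β-carbon of a C8 enone that lies 1,4 to C3, so the oxygen bridge closes 5-exo.
- Stereochemistry: C7 from (S)-carvone; C6 by hydride addition anti to the C7 side chain; C10 and C3 together under thermodynamic control in the oxa-Michael closure; C8 by hydride reduction; the acyl centre from (R)-2-methylbutanoic acid.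

Key step: step 10

Remark: atom numbers are germacrane numbers of the target (ring C1–C10, lactone carbons C11–C13, C14 on C10, C15 on C4). The configurations drawn at C3 and C8 in compounds 3–14 are those expected for the major isomers and do not matter, because both centres become trigonal in step 10. Compounds 1, 11 and 19 are taken as commercial.

**Step 1**
Reactants: 1 (S)-(+)-carvone
Product: 3 trans-6-(triethylsilyloxy)carvone (silyloxy on C8 anti to the isopropenyl group), via triethylsilyl dienol ether 2 (not isolated)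
Conditions: LiN(i-Pr)2, THF, −78 °C; Et3SiCl; then mCPBA, NaHCO3, CH2Cl2, −20 °C
Reagents that add atoms: chlorotriethylsilane CC[Si](Cl)(CC)CC; mCPBA O=C(OO)c1cccc(Cl)c1
Why: Kinetic deprotonation at the α′-CH2 (C8) and O-silylation give the cross-conjugated dienol ether, whose electron-rich enol double bond should be epoxidised anti to the isopropenyl group and rearrange by 1,4-silyl shift to the α-silyloxy ketone (Rubottom oxidation); C7 is untouched.

**Step 2**
Reactants: 3
Product: 4 1-ethenyl-2-methyl-5-(prop-1-en-2-yl)-6-(triethylsilyloxy)cyclohex-2-en-1-ol (vinyl anti to isopropenyl)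
Conditions: CH2=CHMgBr, THF, −78 → −20 °C; then H2O
Reagents that add atoms: vinylmagnesium bromide C=C[Mg]Br
Why: Grignard 1,2-addition to the enone carbonyl (C3) brings in C2 and C1; attack anti to the C7 substituent is expected, and the new centre is erased in step 10.

**Step 3**
Reactants: 4
Product: 5 4-ethenyl-4-hydroxy-3-methyl-6-(prop-1-en-2-yl)-5-(triethylsilyloxy)cyclohex-2-en-1-one (C6 ketone)
Conditions: Rh2(cap)4 (dirhodium tetrakis(caprolactamate), 1 mol%), t-BuOOH (70% aq.), ClCH2CH2Cl, 40 °C, no base
Reagents that add atoms: tert-butyl hydroperoxide CC(C)(C)OO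
Why: Metal-catalysed radical allylic C–H oxidation of a cyclohexene to the enone should take the ring methylene C6, the only secondary allylic position of the trisubstituted alkene (C3 is quaternary, so no isomeric enone can form); the free tertiary alcohol is inert to this chromium-free oxidant and no stereocentre is made.

**Step 4**
Reactants: 5
Product: 6 4-ethenyl-4-hydroxy-6-(3-hydroxyprop-1-en-2-yl)-3-methyl-5-(triethylsilyloxy)cyclohex-2-en-1-one
Conditions: SeO2 (0.3 equiv), t-BuOOH, CH2Cl2, 0 °C → rt
Reagents that add atoms: tert-butyl hydroperoxide CC(C)(C)OO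
Why: SeO2 allylic hydroxylation (Riley oxidation, ene reaction then [2,3]-shift) should oxidise the methyl group of the 1,1-disubstituted alkene (C12), because the ring alkene is now a deactivated enone and the vinyl group has no allylic hydrogen; no stereocentre is made.

**Step 5**
Reactants: 6
Product: 7 1-ethenyl-5-(3-hydroxyprop-1-en-2-yl)-2-methyl-6-(triethylsilyloxy)cyclohex-2-ene-1,4-diol (C6 hydroxyl cis to the C7 side chain)
Conditions: LiBH(s-Bu)3, THF, −78 °C; then H2O
Reagents that add atoms: none
Why: The bulky hydride should add 1,2 to the β,β-disubstituted enone from the face opposite the C7 side chain (the cis selectivity of 2-alkylcyclohexanones), which sets C6 with its oxygen cis to that side chain as the cis-fused lactone requires.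

**Step 6**
Reactants: 7
Product: 8 6,12-bis(triisopropylsilyl) ether of 7
Conditions: i-Pr3SiOTf, 2,6-lutidine, CH2Cl2, −78 → 0 °C
Reagents that add atoms: triisopropylsilyl triflate CC(C)[Si](OS(=O)(=O)C(F)(F)F)(C(C)C)C(C)C
Why: Silylation should cap the primary C12 and secondary C6 hydroxyls, while the tertiary C3 hydroxyl is too hindered to react and stays free for step 10.

**Step 7**
Reactants: 8
Product: 9 1-ethenyl-2-methyl-4-(triisopropylsilyloxy)-5-[3-(triisopropylsilyloxy)prop-1-en-2-yl]cyclohex-2-ene-1,6-diol
Conditions: HF·pyridine, pyridine, THF, 0 °C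
Reagents that add atoms: none
Why: Buffered HF should cleave the triethylsilyl ether much faster than the bulkier triisopropylsilyl ethers (selective desilylation by size at silicon), freeing the C8 hydroxyl.

**Step 8**
Reactants: 9
Product: 10 2-ethenyl-2-hydroxy-3-methyl-5-(triisopropylsilyloxy)-6-[3-(triisopropylsilyloxy)prop-1-en-2-yl]cyclohex-3-en-1-one (C8 ketone)
Conditions: IBX, DMSO, rt
Reagents that add atoms: none
Why: IBX oxidises the secondary alcohol of a 1,2-diol to the α-hydroxy ketone without glycol cleavage and without base, so the C7 centre α to the new ketone and the β-silyloxy group should survive.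

**Step 9**
Reactants: 10; 11 tert-butyldimethyl(prop-2-yn-1-yloxy)silane
Product: 13 6-[3-(tert-butyldimethylsilyloxy)prop-1-yn-1-yl]-1-ethenyl-2-methyl-4-(triisopropylsilyloxy)-5-[3-(triisopropylsilyloxy)prop-1-en-2-yl]cyclohex-2-ene-1,6-diol (cis-diol), via lithium acetylide 12 (not isolated)
Conditions: 11, n-BuLi, THF, −78 °C; then 10, −78 → −40 °C; then H2O
Reagents that add atoms: none
Why: Acetylide 1,2-addition to the ketone (the first equivalent deprotonates the C3 hydroxyl) puts C9, C10 and C14 on C8; attack anti to the pseudo-axial C6 silyloxy group is expected, and either C8 epimer can place the alkyne gauche to the vinyl group in an accessible conformer.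

**Step 10**
Reactants: 13
Product: 17 bridged hemiketal ketone (3-hydroxy-3,10-epoxy-8-oxo ten-membered ring), via dipotassium dialkoxide 14 (not isolated), via dipotassium bis-enolate 15 (not isolated), via cyclodecadienedione 16 (not isolated)
Conditions: KH, 18-crown-6, THF, 0 °C → rt; then AcOH–NaOAc buffer (pH 4.5), THF–H2O, rt
Reagents that add atoms: water O
Why: KH/18-crown-6 converts the diol into dialkoxide 14, whose doubly oxygenated C3–C8 bond cleaves in a dianion-accelerated acetylenic oxy-Cope [3,3] shift while the vinyl terminus C1 bonds to the alkyne carbon C10, giving the ten-membered C3 enolate/C8 allenolate 15; buffered protonation gives the 3,8-dione 16 with a C9=C10 enone, and the hydrate of the C3 ketone then adds to C10 to give 17. The closest known reactions are the anionic oxy-Cope ring expansions of 1,2-dialkenyl- and 1-alkynyl-2-alkenyl-cyclohexanols and -1,2-diols to cyclodecenones used for germacranes, and hemiketal oxa-Michael closures of bridged ketals. The carbocycle is closed by the sigmatropic ring expansion from six to ten members (C4=C5 stays Z because it was the ring alkene of carvone), and the oxolane by a 5-exo-trig oxa-Michael addition. C6 and C7 are not touched; C10, and C3 which is tied to it by the one-atom bridge, should be set under thermodynamic control, because the oxa-Michael addition is reversible and the isomer that places the bulky silyloxymethyl group on the face away from the C6 and C7 substituents should prevail. The step needs cleavage of C3–C8 and not of C7–C8 (the alkyne and the C7 propenyl group also form a 1,5-enyne), which the second alkoxide on C3 should secure by making C3–C8 the weakest bond; it also needs the oxa-Michael addition to outrun transannular aldol reactions of the dione, which the weakly acidic, enolate-free quench should favour.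

**Step 11**
Reactants: 17
Product: 18 C8 alcohol of 17 (hydroxyl cis to the C7 side chain)
Conditions: Zn(BH4)2, Et2O, −20 °C; then H2O
Reagents that add atoms: none
Why: In this neutral chelating reduction, zinc bridging the C8 carbonyl and the ring oxygen on C10 lies on the same face as the C7 side chain, so hydride should arrive from the other face and give the C8 alcohol cis to the side chain and 1,3-syn to the ring oxygen; the hemiketal should stay closed without base.

**Step 12**
Reactants: 18; 19 (R)-2-methylbutanoic acid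
Product: 20 C8 (R)-2-methylbutanoate of 18
Conditions: DCC, DMAP (cat.), CH2Cl2, 0 °C → rt
Reagents that add atoms: none
Why: Steglich esterification should acylate the secondary C8 hydroxyl with retention, the tertiary hemiketal hydroxyl being unreactive, and the α-centre of the acid is not enolised under these conditions.

**Step 13**
Reactants: 20
Product: 21 6,12,14-triol hemiketal ester
Conditions: HF·pyridine, pyridine, THF, 0 °C → rt
Reagents that add atoms: none
Why: Fluoride desilylation should remove the three silyl ethers under mildly acidic conditions that avoid acyl migration and leave the hemiketal and the ester intact.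

**Step 14**
Reactants: 21
Product: 22 target
Conditions: MnO2 (activated, excess), CH2Cl2, rt
Reagents that add atoms: none
Why: MnO2 should oxidise the primary allylic C12 hydroxyl to the enal, which the cis C6 hydroxyl traps as a lactol that is oxidised on to the α-methylene-γ-lactone (oxidative lactonisation of a 2-methylene-1,4-diol); the non-allylic C14 hydroxyl and the tertiary hemiketal hydroxyl are not oxidised and no stereocentre changes.

**Compound list**
1 | (S)-(+)-carvone, (5S)-2-methyl-5-(prop-1-en-2-yl)cyclohex-2-en-1-one | CC1=CC[C@@H](CC1=O)C(C)=C | starting material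
2 | triethylsilyl dienol ether of 1, triethyl{[6-methyl-3-(prop-1-en-2-yl)cyclohexa-1,5-dien-1-yl]oxy}silane | CC1=CC[C@@H](C=C1O[Si](CC)(CC)CC)C(C)=C | intermediate
3 | 2-methyl-5-(prop-1-en-2-yl)-6-(triethylsilyloxy)cyclohex-2-en-1-one, silyloxy trans to isopropenyl | CC1=CC[C@@H]([C@@H](O[Si](CC)(CC)CC)C1=O)C(C)=C | intermediate
4 | 1-ethenyl-2-methyl-5-(prop-1-en-2-yl)-6-(triethylsilyloxy)cyclohex-2-en-1-ol, vinyl trans to isopropenyl, hydroxyl trans to silyloxy | CC1=CC[C@@H]([C@@H](O[Si](CC)(CC)CC)[C@@]1(O)C=C)C(C)=C | intermediate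
5 | 4-ethenyl-4-hydroxy-3-methyl-6-(prop-1-en-2-yl)-5-(triethylsilyloxy)cyclohex-2-en-1-one | CC1=CC(=O)[C@@H]([C@@H](O[Si](CC)(CC)CC)[C@@]1(O)C=C)C(C)=C | intermediate
6 | 4-ethenyl-4-hydroxy-6-(3-hydroxyprop-1-en-2-yl)-3-methyl-5-(triethylsilyloxy)cyclohex-2-en-1-one | CC1=CC(=O)[C@@H]([C@@H](O[Si](CC)(CC)CC)[C@@]1(O)C=C)C(=C)CO | intermediate
7 | 1-ethenyl-5-(3-hydroxyprop-1-en-2-yl)-2-methyl-6-(triethylsilyloxy)cyclohex-2-ene-1,4-diol, 4-hydroxyl cis to the side chain on C5 | CC1=C[C@H](O)[C@@H]([C@@H](O[Si](CC)(CC)CC)[C@@]1(O)C=C)C(=C)CO | intermediate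
8 | bis(triisopropylsilyl) ether of 7 at the 4-hydroxyl and the side-chain hydroxyl | CC1=C[C@H](O[Si](C(C)C)(C(C)C)C(C)C)[C@@H]([C@@H](O[Si](CC)(CC)CC)[C@@]1(O)C=C)C(=C)CO[Si](C(C)C)(C(C)C)C(C)C | intermediate
9 | 1-ethenyl-2-methyl-4-(triisopropylsilyloxy)-5-[3-(triisopropylsilyloxy)prop-1-en-2-yl]cyclohex-2-ene-1,6-diol | CC1=C[C@H](O[Si](C(C)C)(C(C)C)C(C)C)[C@@H]([C@@H](O)[C@@]1(O)C=C)C(=C)CO[Si](C(C)C)(C(C)C)C(C)C | intermediate
10 | 2-ethenyl-2-hydroxy-3-methyl-5-(triisopropylsilyloxy)-6-[3-(triisopropylsilyloxy)prop-1-en-2-yl]cyclohex-3-en-1-one | CC1=C[C@H](O[Si](C(C)C)(C(C)C)C(C)C)[C@@H](C(=O)[C@@]1(O)C=C)C(=C)CO[Si](C(C)C)(C(C)C)C(C)C | intermediate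
11 | tert-butyldimethyl(prop-2-yn-1-yloxy)silane | C#CCO[Si](C)(C)C(C)(C)C | starting material
12 | lithium acetylide of 11 | [Li]C#CCO[Si](C)(C)C(C)(C)C | intermediate
13 | 6-[3-(tert-butyldimethylsilyloxy)prop-1-yn-1-yl]-1-ethenyl-2-methyl-4-(triisopropylsilyloxy)-5-[3-(triisopropylsilyloxy)prop-1-en-2-yl]cyclohex-2-ene-1,6-diol, cis-diol with vinyl and alkynyl cis | CC1=C[C@H](O[Si](C(C)C)(C(C)C)C(C)C)[C@@H]([C@@](O)(C#CCO[Si](C)(C)C(C)(C)C)[C@@]1(O)C=C)C(=C)CO[Si](C(C)C)(C(C)C)C(C)C | intermediate
14 | dipotassium dialkoxide of 13 | CC1=C[C@H](O[Si](C(C)C)(C(C)C)C(C)C)[C@@H]([C@@]([O-])(C#CCO[Si](C)(C)C(C)(C)C)[C@@]1([O-])C=C)C(=C)CO[Si](C(C)C)(C(C)C)C(C)C.[K+].[K+] | intermediate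
15 | dipotassium bis-enolate of the ten-membered ring: C3 enolate (C2=C3), C8 allenolate (C8=C9=C10), 4Z alkene, silyl ethers at O6, O12 and O14 | C=C(CO[Si](C(C)C)(C(C)C)C(C)C)[C@H]1[C@@H](O[Si](C(C)C)(C(C)C)C(C)C)/C=C(/C)C([O-])=CCC(CO[Si](C)(C)C(C)(C)C)=C=C1[O-].[K+].[K+] | intermediate
16 | (4Z)-cyclodeca-4,9-diene-3,8-dione (germacrane numbering) carrying 6-OSi(i-Pr)3, the 7-[3-(triisopropylsilyloxy)prop-1-en-2-yl] group, 10-CH2OSi(t-Bu)Me2 and 4-methyl | C=C(CO[Si](C(C)C)(C(C)C)C(C)C)[C@H]1[C@@H](O[Si](C(C)C)(C(C)C)C(C)C)/C=C(/C)C(=O)CCC(CO[Si](C)(C)C(C)(C)C)=CC1=O | intermediate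
17 | bridged hemiketal ketone: 3-hydroxy-3,10-epoxy-8-oxo ring, oxygen bridge on the face of the C6 and C7 substituents, silyl ethers as in 16 | C=C(CO[Si](C(C)C)(C(C)C)C(C)C)[C@H]1[C@@H](O[Si](C(C)C)(C(C)C)C(C)C)/C=C(/C)[C@]2(O)CC[C@](CO[Si](C)(C)C(C)(C)C)(CC1=O)O2 | intermediate
18 | C8 alcohol of 17, 8-hydroxyl cis to the C7 side chain | C=C(CO[Si](C(C)C)(C(C)C)C(C)C)[C@H]1[C@@H](O[Si](C(C)C)(C(C)C)C(C)C)/C=C(/C)[C@]2(O)CC[C@](CO[Si](C)(C)C(C)(C)C)(C[C@H]1O)O2 | intermediate
19 | (R)-2-methylbutanoic acid | CC[C@@H](C)C(=O)O | starting material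
20 | C8 (R)-2-methylbutanoate of 18 | C=C(CO[Si](C(C)C)(C(C)C)C(C)C)[C@H]1[C@@H](O[Si](C(C)C)(C(C)C)C(C)C)/C=C(/C)[C@]2(O)CC[C@](CO[Si](C)(C)C(C)(C)C)(C[C@H]1OC(=O)[C@H](C)CC)O2 | intermediate
21 | desilylated 20: 6,12,14-triol with the 3-hydroxy-3,10-epoxy hemiketal and the C8 ester | C=C(CO)[C@H]1[C@@H](O)/C=C(/C)[C@]2(O)CC[C@](CO)(C[C@H]1OC(=O)[C@H](C)CC)O2 | intermediate
22 | target, (3S,6S,7R,8R,10R)-3-hydroxy-3,10-epoxy-14-hydroxy-8-[(R)-2-methylbutanoyloxy]germacra-4Z,11(13)-dien-6,12-olide | C=C1C(=O)O[C@H]2/C=C(/C)[C@]3(O)CC[C@](CO)(C[C@@H](OC(=O)[C@H](C)CC)[C@@H]12)O3 | target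

**Step count and risks**
Total step count: 14. Longest linear sequence: 14 steps, from (S)-carvone 1 (11 and 19 are used as bought).

The three steps most likely to fail:

1. Step 10. The oxygen bridge may close on the wrong face of the C9=C10 enone (poor facial selectivity), or transannular aldol reaction of the dione may compete with the oxa-Michael addition. The fallback makes the C10–O bond stepwise and under reagent control. It sets out from 13: the same KH/18-crown-6 rearrangement is run, but bis-enolate 15 is trapped with Et3SiCl at −78 °C to give the bis(triethylsilyl) ether F1. Wet silica gel hydrolyses only the labile siloxyallene of F1 and leaves the enone silyl enol ether F2, in which C3 is masked. Catalytic asymmetric nucleophilic epoxidation of the enone (t-BuOOH, La(OiPr)3, BINOL, Ph3As=O; the BINOL antipode is chosen for the required face) gives the epoxy ketone F3. SmI2 in THF–MeOH at −90 °C cleaves the Cα–O bond to the β-hydroxy ketone F4. PPTS in wet acetone then hydrolyses the enol ether, the C10 hydroxyl closes onto the C3 ketone, and the route is rejoined at 17.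

2. Step 3. Hydrogen abstraction may lack site selectivity (the tertiary allylic C7–H or the side-chain methyl may react), and the isopropenyl group may move into conjugation with the new enone. The fallback uses an ionic ene-type oxidant on a capped alcohol. It sets out from 4: TMS-imidazole in CH2Cl2 gives the trimethylsilyl ether F5. Stoichiometric CrO3·3,5-dimethylpyrazole (CH2Cl2, −20 °C) favours the unhindered ring methylene next to a trisubstituted alkene and cannot transpose the capped carbinol, and gives the enone F6. Citric acid in MeOH at 0 °C removes the trimethylsilyl group and the route is rejoined at 5.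

3. Step 11. Hydride may add to the other face of the C8 ketone. The fallback keeps that product and corrects the centre during acylation. It sets out from 17: the reduction then gives the C8-epimeric alcohol F7, which is esterified with inversion under Mitsunobu conditions (PPh3, DIAD, acid 19, toluene, 0 °C → rt) to give 20 directly, where the route is rejoined.

**Further compounds**
F1 | step 10 | bis(triethylsilyl) ether of 15: C3 triethylsilyl enol ether and C8 triethylsiloxyallene of the ten-membered ring | C=C(CO[Si](C(C)C)(C(C)C)C(C)C)[C@H]1[C@@H](O[Si](C(C)C)(C(C)C)C(C)C)/C=C(/C)C(O[Si](CC)(CC)CC)=CCC(CO[Si](C)(C)C(C)(C)C)=C=C1O[Si](CC)(CC)CC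
F2 | step 10 | C3 triethylsilyl enol ether of dione 16 (C8 enone free) | C=C(CO[Si](C(C)C)(C(C)C)C(C)C)[C@H]1[C@@H](O[Si](C(C)C)(C(C)C)C(C)C)/C=C(/C)C(O[Si](CC)(CC)CC)=CCC(CO[Si](C)(C)C(C)(C)C)=CC1=O
F3 | step 10 | 9,10-epoxy-8-ketone of F2, epoxide oxygen on the face required at C10 | C=C(CO[Si](C(C)C)(C(C)C)C(C)C)[C@H]1[C@@H](O[Si](C(C)C)(C(C)C)C(C)C)/C=C(/C)C(O[Si](CC)(CC)CC)=CC[C@@]2(CO[Si](C)(C)C(C)(C)C)OC2C1=O
F4 | step 10 | 10-hydroxy-8-ketone with the C3 triethylsilyl enol ether | C=C(CO[Si](C(C)C)(C(C)C)C(C)C)[C@H]1[C@@H](O[Si](C(C)C)(C(C)C)C(C)C)/C=C(/C)C(O[Si](CC)(CC)CC)=CC[C@](O)(CO[Si](C)(C)C(C)(C)C)CC1=O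
F5 | step 3 | trimethylsilyl ether of 4 at the tertiary hydroxyl | CC1=CC[C@@H]([C@@H](O[Si](CC)(CC)CC)[C@@]1(O[Si](C)(C)C)C=C)C(C)=C
F6 | step 3 | trimethylsilyl ether of 5 at the tertiary hydroxyl | CC1=CC(=O)[C@@H]([C@@H](O[Si](CC)(CC)CC)[C@@]1(O[Si](C)(C)C)C=C)C(C)=C
F7 | step 11 | C8 epimer of alcohol 18 | C=C(CO[Si](C(C)C)(C(C)C)C(C)C)[C@H]1[C@@H](O[Si](C(C)C)(C(C)C)C(C)C)/C=C(/C)[C@]2(O)CC[C@](CO[Si](C)(C)C(C)(C)C)(C[C@@H]1O)O2
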